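## Retrosynthetic overview

1. Ring C is bought as an arene (1,2,4-trimethoxybenzene) and becomes the hydroxyquinone only in the last two steps; ring B (C1–C2–C3–C4–C4a–C8a, target locants) is the last ring to be closed, in step 7.
2. Enabling feature: C1 of ring B, with its methyl group and the first CH2 of its ester arm, is an isopropenyl group that has gained an aryl bond (C1–C8a) and an alkyl bond, and its ring neighbour C2 carries an intact isopropenyl group. Cutting C1–C8a and the CH2–CH2 bond of the arm therefore leaves C2 as a prochiral carbon with two identical isopropenyl groups.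
3. Key disconnection: a nickel-catalysed enantioselective reductive aryl-alkylation joins two electrophilic carbons (C8a–Br and a CH2–Br) across one of the two enantiotopic alkenes; from an achiral ketone it closes ring B 6-exo, sets C1 and C2 and attaches the arm in one operation.
4. The achiral ketone comes from the aryl methyl ketone by aldol condensation with methacrolein and rhodium-catalysed 1,4-addition of an isopropenylboronate; after the key step the arm terminus is oxidised to the methyl ester.

Key step: step 7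

Remark on locants: C1 to C8a in the Why lines are the locants of the target name (C1 quaternary carbon, C2 CH with the isopropenyl group, C3 CH2, C4 ring-B ketone, C4a and C8a ring fusion, C5 to C8 ring C).
The route is written for the ligand enantiomer that leads to the (3S,4S) product 15.

## Route

Step 1
Reactants: 1 1,2,4-trimethoxybenzene; 2 acetone
Product: 4 2-(2,3,6-trimethoxyphenyl)propan-2-ol, via aryllithium 3 (not isolated)
Conditions: n-C4H9Li, THF, 0 °C; then 2, −78 → 20 °C; H2O
Reagents that add atoms: none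
Why: Directed ortho-metalation takes place at the only C–H flanked by two methoxy groups, and the aryllithium adds to the carbonyl group of acetone (1,2-addition).

Step 2
Reactants: 4 2-(2,3,6-trimethoxyphenyl)propan-2-ol
Product: 5 1,2,4-trimethoxy-3-(propan-2-yl)benzene
Conditions: Et3SiH, CF3CO2H, CH2Cl2, 0 → 20 °C
Reagents that add atoms: none
Why: Ionic hydrogenation: the acid ionises the tertiary benzylic alcohol to a cation stabilised by the two ortho methoxy groups, and the silane delivers hydride to it.

Step 3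
Reactants: 5 1,2,4-trimethoxy-3-(propan-2-yl)benzene; 6 acetic anhydride
Product: 7 1-[2,4,5-trimethoxy-3-(propan-2-yl)phenyl]ethan-1-one
Conditions: Sc(OSO2CF3)3 (10 mol %), MeNO2, 50 °C
Reagents that add atoms: none
Why: Friedel–Crafts acylation; of the two free positions, the one ortho to one methoxy group and para to a second (the later C4a) should be more electron-rich than the one that is only ortho to a methoxy group and para to the alkyl group.

Step 4
Reactants: 7 1-[2,4,5-trimethoxy-3-(propan-2-yl)phenyl]ethan-1-one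
Product: 8 1-[2-bromo-3,4,6-trimethoxy-5-(propan-2-yl)phenyl]ethan-1-one
Conditions: N-bromosuccinimide, MeCN, 0 → 20 °C, dark
Reagents that add atoms: N-bromosuccinimide O=C1CCC(=O)N1Br
Why: Electrophilic aromatic bromination at the only ring C–H left (the later C8a), activated by its ortho methoxy group; a polar solvent without acid or radical initiator keeps bromination away from the methyl ketone.

Step 5
Reactants: 8 1-[2-bromo-3,4,6-trimethoxy-5-(propan-2-yl)phenyl]ethan-1-one; 9 2-methylprop-2-enal
Product: 11 (2E)-1-[2-bromo-3,4,6-trimethoxy-5-(propan-2-yl)phenyl]-4-methylpenta-2,4-dien-1-one, via aldol adduct 10 (not isolated)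
Conditions: Ba(OH)2·8H2O, EtOH, 0 → 20 °C
Reagents that add atoms: none
Why: Claisen–Schmidt aldol condensation: the methyl ketone enolate adds to the non-enolisable aldehyde, and the aldol loses water (E1cB) to give the conjugated E-dienone.

Step 6
Reactants: 11 (2E)-1-[2-bromo-3,4,6-trimethoxy-5-(propan-2-yl)phenyl]-4-methylpenta-2,4-dien-1-one; 12 4,4,5,5-tetramethyl-2-(prop-1-en-2-yl)-1,3,2-dioxaborolane
Product: 13 1-[2-bromo-3,4,6-trimethoxy-5-(propan-2-yl)phenyl]-4-methyl-3-(prop-1-en-2-yl)pent-4-en-1-one
Conditions: [Rh(OH)(C8H12)]2 (3 mol %; C8H12 = cycloocta-1,5-diene), KOH (0.2 equiv), 1,4-dioxane/H2O 10:1, 40 °C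
Reagents that add atoms: none
Why: Hayashi–Miyaura conjugate addition: the isopropenylrhodium species formed by transmetalation inserts the carbonyl-activated 2,3-double bond to give an oxa-π-allylrhodium species that water protonates, so the addition should be 1,4 and not 1,6; the new carbon bears two identical isopropenyl groups and is not a stereocentre.

Step 7
Reactants: 13 1-[2-bromo-3,4,6-trimethoxy-5-(propan-2-yl)phenyl]-4-methyl-3-(prop-1-en-2-yl)pent-4-en-1-one; 14 (2-bromoethoxy)(tert-butyl)dimethylsilane
Product: 15 (3S,4S)-4-(3-{[tert-butyl(dimethyl)silyl]oxy}propyl)-5,6,8-trimethoxy-4-methyl-7-(propan-2-yl)-3-(prop-1-en-2-yl)-3,4-dihydronaphthalen-1(2H)-one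
Conditions: NiBr2·CH3OCH2CH2OCH3 (10 mol %), C2-symmetric 4,4'-di(propan-2-yl)-4,4',5,5'-tetrahydro-2,2'-bi-1,3-oxazole (12 mol %, enantiomer chosen for the (3S,4S) product), Mn powder (3 equiv), NaI (0.5 equiv), N,N-dimethylacetamide, 20 °C, 14 added over 6 h
Reagents that add atoms: none
Why: Proposed new method: oxidative addition of the C–Br bond of 13 to zerovalent nickel is followed by a 6-exo-trig syn-arylnickelation of one of the two enantiotopic isopropenyl groups, which closes ring B through the bond C8a–C1, and the neopentyl-type alkylnickel species, which has no β-hydrogen because C1 is quaternary, takes up the primary radical that monovalent nickel abstracts from 14 and forms the CH2–CH2 bond by reductive elimination from trivalent nickel, while Mn returns the catalyst. The closest known reaction type is the nickel-catalysed enantioselective reductive aryl-alkylation of aryl bromides that carry a tethered 1,1-disubstituted alkene with primary alkyl bromides; new are the choice between two enantiotopic alkenes and the ketone in the tether. C1 is set by the chiral bis(oxazoline) ligand, which decides the alkene face that receives the aryl group in the irreversible insertion. C2 is set by which isopropenyl group inserts, and this choice is tied to the face: in the chair-like transition state the spectator isopropenyl group lies anti to the nickel-bearing CH2 group, since gauche to it it would meet A(1,3) strain with the inserting =CH2 and the ligand sphere, so the arm and the isopropenyl group should end up trans and the methyl group cis to it. The step needs cyclisation before intermolecular aryl–alkyl coupling, which the intramolecular insertion and the slow addition of the unactivated bromide 14 secure, and exo regiochemistry, which the ring size (6-exo against 7-endo) secures.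

Step 8
Reactants: 15 (3S,4S)-4-(3-{[tert-butyl(dimethyl)silyl]oxy}propyl)-5,6,8-trimethoxy-4-methyl-7-(propan-2-yl)-3-(prop-1-en-2-yl)-3,4-dihydronaphthalen-1(2H)-one
Product: 18 3-[(1S,2S)-5,7,8-trimethoxy-1-methyl-4-oxo-6-(propan-2-yl)-2-(prop-1-en-2-yl)-1,2,3,4-tetrahydronaphthalen-1-yl]propanoic acid, via primary alcohol 16 (not isolated), via aldehyde 17 (not isolated)
Conditions: CrO3, H2SO4, H2O, acetone, 0 °C
Reagents that add atoms: water O
Why: Jones oxidation: the aqueous acid cleaves the primary silyl ether and chromic acid oxidises the alcohol through the aldehyde hydrate to the acid; neither stereocentre is α to a carbonyl group, so both should stay untouched.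

Step 9
Reactants: 18 3-[(1S,2S)-5,7,8-trimethoxy-1-methyl-4-oxo-6-(propan-2-yl)-2-(prop-1-en-2-yl)-1,2,3,4-tetrahydronaphthalen-1-yl]propanoic acid
Product: 19 methyl 3-[(1S,2S)-5,7,8-trimethoxy-1-methyl-4-oxo-6-(propan-2-yl)-2-(prop-1-en-2-yl)-1,2,3,4-tetrahydronaphthalen-1-yl]propanoate
Conditions: Me3SiCHN2, MeOH/toluene 1:4, 0 °C
Reagents that add atoms: (trimethylsilyl)diazomethane C[Si](C)(C)C=[N+]=[N-]
Why: O-Methylation of the acid by the diazoalkane (proton transfer, then SN2 by the carboxylate) under neutral conditions that leave the isopropenyl group and the ketone alone.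

Step 10
Reactants: 19 methyl 3-[(1S,2S)-5,7,8-trimethoxy-1-methyl-4-oxo-6-(propan-2-yl)-2-(prop-1-en-2-yl)-1,2,3,4-tetrahydronaphthalen-1-yl]propanoate
Product: 20 methyl 3-[(1S,2S)-7-methoxy-1-methyl-4,5,8-trioxo-6-(propan-2-yl)-2-(prop-1-en-2-yl)-1,2,3,4,5,8-hexahydronaphthalen-1-yl]propanoate
Conditions: (NH4)2Ce(NO3)6 (2.5 equiv), MeCN/H2O 2:1, 0 °C
Reagents that add atoms: water O
Why: Oxidative demethylation by tetravalent cerium: two one-electron oxidations of the arene with attack of water at the two methoxy-bearing carbons that stand para to each other (C5 and C8) give the para-quinone, and the third methoxy group (C7) stays as a vinylogous ester.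

Step 11
Reactants: 20 methyl 3-[(1S,2S)-7-methoxy-1-methyl-4,5,8-trioxo-6-(propan-2-yl)-2-(prop-1-en-2-yl)-1,2,3,4,5,8-hexahydronaphthalen-1-yl]propanoate
Product: 22 methyl 3-[(1S,2S)-7-hydroxy-1-methyl-4,5,8-trioxo-6-(propan-2-yl)-2-(prop-1-en-2-yl)-1,2,3,4,5,8-hexahydronaphthalen-1-yl]propanoate, via dichloroboryl ether 21 (not isolated)
Conditions: BCl3 (1.2 equiv), CH2Cl2, −78 → −20 °C; then H2O
Reagents that add atoms: none
Why: Chelation-controlled ether cleavage: BCl3 binds the C8 carbonyl oxygen and the neighbouring C7 methoxy oxygen, chloride removes the methyl group by SN2 and water frees the hydroxyquinone; the unchelated methyl ester and the alkene should be spared at low temperature.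

## Compound list

1 | 1,2,4-trimethoxybenzene | COc1ccc(OC)c(OC)c1 | starting material
2 | acetone | CC(C)=O | starting material
3 | (2,3,6-trimethoxyphenyl)lithium (not isolated) | [Li]c1c(OC)ccc(OC)c1OC | intermediate
4 | 2-(2,3,6-trimethoxyphenyl)propan-2-ol | COc1ccc(OC)c(OC)c1C(C)(C)O | intermediate
5 | 1,2,4-trimethoxy-3-(propan-2-yl)benzene | COc1ccc(OC)c(OC)c1C(C)C | intermediate
6 | acetic anhydride | CC(=O)OC(C)=O | starting material
7 | 1-[2,4,5-trimethoxy-3-(propan-2-yl)phenyl]ethan-1-one | CC(=O)c1cc(OC)c(OC)c(C(C)C)c1OC | intermediate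
8 | 1-[2-bromo-3,4,6-trimethoxy-5-(propan-2-yl)phenyl]ethan-1-one | CC(=O)c1c(Br)c(OC)c(OC)c(C(C)C)c1OC | intermediate
9 | 2-methylprop-2-enal (methacrolein) | C=C(C)C=O | starting material
10 | 1-[2-bromo-3,4,6-trimethoxy-5-(propan-2-yl)phenyl]-3-hydroxy-4-methylpent-4-en-1-one, racemic (not isolated) | C=C(C)C(O)CC(=O)c1c(Br)c(OC)c(OC)c(C(C)C)c1OC | intermediate
11 | (2E)-1-[2-bromo-3,4,6-trimethoxy-5-(propan-2-yl)phenyl]-4-methylpenta-2,4-dien-1-one | C=C(C)/C=C/C(=O)c1c(Br)c(OC)c(OC)c(C(C)C)c1OC | intermediate
12 | 4,4,5,5-tetramethyl-2-(prop-1-en-2-yl)-1,3,2-dioxaborolane | C=C(C)B1OC(C)(C)C(C)(C)O1 | starting material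
13 | 1-[2-bromo-3,4,6-trimethoxy-5-(propan-2-yl)phenyl]-4-methyl-3-(prop-1-en-2-yl)pent-4-en-1-one | C=C(C)C(CC(=O)c1c(Br)c(OC)c(OC)c(C(C)C)c1OC)C(C)=C | intermediate
14 | (2-bromoethoxy)(tert-butyl)dimethylsilane | BrCCO[Si](C)(C)C(C)(C)C | starting material
15 | (3S,4S)-4-(3-{[tert-butyl(dimethyl)silyl]oxy}propyl)-5,6,8-trimethoxy-4-methyl-7-(propan-2-yl)-3-(prop-1-en-2-yl)-3,4-dihydronaphthalen-1(2H)-one | C=C(C)[C@@H]1CC(=O)c2c(OC)c(C(C)C)c(OC)c(OC)c2[C@@]1(C)CCCO[Si](C)(C)C(C)(C)C | intermediate
16 | (3S,4S)-4-(3-hydroxypropyl)-5,6,8-trimethoxy-4-methyl-7-(propan-2-yl)-3-(prop-1-en-2-yl)-3,4-dihydronaphthalen-1(2H)-one (not isolated) | C=C(C)[C@@H]1CC(=O)c2c(OC)c(C(C)C)c(OC)c(OC)c2[C@@]1(C)CCCO | intermediate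
17 | 3-[(1S,2S)-5,7,8-trimethoxy-1-methyl-4-oxo-6-(propan-2-yl)-2-(prop-1-en-2-yl)-1,2,3,4-tetrahydronaphthalen-1-yl]propanal (not isolated) | C=C(C)[C@@H]1CC(=O)c2c(OC)c(C(C)C)c(OC)c(OC)c2[C@@]1(C)CCC=O | intermediate
18 | 3-[(1S,2S)-5,7,8-trimethoxy-1-methyl-4-oxo-6-(propan-2-yl)-2-(prop-1-en-2-yl)-1,2,3,4-tetrahydronaphthalen-1-yl]propanoic acid | C=C(C)[C@@H]1CC(=O)c2c(OC)c(C(C)C)c(OC)c(OC)c2[C@@]1(C)CCC(=O)O | intermediate
19 | methyl 3-[(1S,2S)-5,7,8-trimethoxy-1-methyl-4-oxo-6-(propan-2-yl)-2-(prop-1-en-2-yl)-1,2,3,4-tetrahydronaphthalen-1-yl]propanoate | C=C(C)[C@@H]1CC(=O)c2c(OC)c(C(C)C)c(OC)c(OC)c2[C@@]1(C)CCC(=O)OC | intermediate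
20 | methyl 3-[(1S,2S)-7-methoxy-1-methyl-4,5,8-trioxo-6-(propan-2-yl)-2-(prop-1-en-2-yl)-1,2,3,4,5,8-hexahydronaphthalen-1-yl]propanoate | C=C(C)[C@@H]1CC(=O)C2=C(C(=O)C(OC)=C(C(C)C)C2=O)[C@@]1(C)CCC(=O)OC | intermediate
21 | methyl 3-[(1S,2S)-7-(dichloroboranyloxy)-1-methyl-4,5,8-trioxo-6-(propan-2-yl)-2-(prop-1-en-2-yl)-1,2,3,4,5,8-hexahydronaphthalen-1-yl]propanoate (not isolated) | C=C(C)[C@@H]1CC(=O)C2=C(C(=O)C(OB(Cl)Cl)=C(C(C)C)C2=O)[C@@]1(C)CCC(=O)OC | intermediate
22 | methyl 3-[(1S,2S)-7-hydroxy-1-methyl-4,5,8-trioxo-6-(propan-2-yl)-2-(prop-1-en-2-yl)-1,2,3,4,5,8-hexahydronaphthalen-1-yl]propanoate | C=C(C)[C@@H]1CC(=O)C2=C(C(=O)C(O)=C(C(C)C)C2=O)[C@@]1(C)CCC(=O)OC | target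

## Step count and risks

Total steps: 11. Longest linear sequence: 11 steps (1 → 22); 2, 6, 9, 12 and 14 are bought.

Steps most likely to fail:

Step 7 (Proposed new method). What may go wrong: the aryl–nickel bond is reduced or coupled with the alkyl bromide before it inserts the hindered alkene, or the ligand tells the two isopropenyl groups apart poorly. The fallback uses known chemistry and sets out from 7, in which the ring position is still a C–H. Condensation of 7 with 9 as in step 5 should give (2E)-4-methyl-1-[2,4,5-trimethoxy-3-(propan-2-yl)phenyl]penta-2,4-dien-1-one F1. Rhodium-catalysed addition of 12 as in step 6 should then give 4-methyl-3-(prop-1-en-2-yl)-1-[2,4,5-trimethoxy-3-(propan-2-yl)phenyl]pent-4-en-1-one F2. A radical alkylation–arylation of the known type follows (methyl bromoacetate, tris(2-phenylpyridinato)iridium, K2HPO4, MeCN, blue light): the ester-stabilised radical adds to the CH2 end of one isopropenyl group, the tertiary radical closes onto the free ring position next to the ketone, and oxidation with loss of a proton restores the arene. This should give racemic methyl 3-[(1RS,2RS)-5,7,8-trimethoxy-1-methyl-4-oxo-6-(propan-2-yl)-2-(prop-1-en-2-yl)-1,2,3,4-tetrahydronaphthalen-1-yl]propanoate F3 beside its cis isomer, with the whole arm in place. Chromatography removes the cis isomer and preparative chromatography on a chiral stationary phase separates the enantiomers; the (1S,2S) enantiomer is 19, where the fallback comes back to the route before step 10.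

Step 10. What may go wrong: slow oxidation of the acyl-deactivated arene, attack of the oxidant on the isopropenyl group, or formation of an ortho-quinone. The fallback sets out from 19. BCl3 (1 equiv) in CH2Cl2 at −78 °C should cleave only the methoxy group ortho to the ring-B ketone (chelation) and give methyl 3-[(1S,2S)-5-hydroxy-7,8-dimethoxy-1-methyl-4-oxo-6-(propan-2-yl)-2-(prop-1-en-2-yl)-1,2,3,4-tetrahydronaphthalen-1-yl]propanoate F4. Oxidation of this para-methoxyphenol with PhI(OAc)2 in MeCN/H2O at 0 °C should give 20, where the fallback comes back to the route.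

Step 11. What may go wrong: addition of hydrogen chloride to the isopropenyl group or cleavage of the methyl ester by the Lewis acid. The fallback sets out from 20. LiOH in THF/H2O at 0 °C should replace the methoxy group at C7 by addition–elimination and hydrolyse the ester as well, giving 3-[(1S,2S)-7-hydroxy-1-methyl-4,5,8-trioxo-6-(propan-2-yl)-2-(prop-1-en-2-yl)-1,2,3,4,5,8-hexahydronaphthalen-1-yl]propanoic acid F5. MeOH with a catalytic amount of H2SO4 at 20 °C should then esterify only the aliphatic acid, since the vinylogous acid of the hydroxyquinone needs heat, and gives 22.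

Further compounds
F1 | step 7 | (2E)-4-methyl-1-[2,4,5-trimethoxy-3-(propan-2-yl)phenyl]penta-2,4-dien-1-one | C=C(C)/C=C/C(=O)c1cc(OC)c(OC)c(C(C)C)c1OC
F2 | step 7 | 4-methyl-3-(prop-1-en-2-yl)-1-[2,4,5-trimethoxy-3-(propan-2-yl)phenyl]pent-4-en-1-one | C=C(C)C(CC(=O)c1cc(OC)c(OC)c(C(C)C)c1OC)C(C)=C
F3 | step 7 | racemic methyl 3-[(1RS,2RS)-5,7,8-trimethoxy-1-methyl-4-oxo-6-(propan-2-yl)-2-(prop-1-en-2-yl)-1,2,3,4-tetrahydronaphthalen-1-yl]propanoate (19 together with its enantiomer) | C=C(C)[C@@H]1CC(=O)c2c(OC)c(C(C)C)c(OC)c(OC)c2[C@@]1(C)CCC(=O)OC.C=C(C)[C@H]1CC(=O)c2c(OC)c(C(C)C)c(OC)c(OC)c2[C@]1(C)CCC(=O)OC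
F4 | step 10 | methyl 3-[(1S,2S)-5-hydroxy-7,8-dimethoxy-1-methyl-4-oxo-6-(propan-2-yl)-2-(prop-1-en-2-yl)-1,2,3,4-tetrahydronaphthalen-1-yl]propanoate | C=C(C)[C@@H]1CC(=O)c2c(O)c(C(C)C)c(OC)c(OC)c2[C@@]1(C)CCC(=O)OC
F5 | step 11 | 3-[(1S,2S)-7-hydroxy-1-methyl-4,5,8-trioxo-6-(propan-2-yl)-2-(prop-1-en-2-yl)-1,2,3,4,5,8-hexahydronaphthalen-1-yl]propanoic acid | C=C(C)[C@@H]1CC(=O)C2=C(C(=O)C(O)=C(C(C)C)C2=O)[C@@]1(C)CCC(=O)O
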